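**Retrosynthetic overview**
- The target comes from its 9-ketone by late reduction, from the C1/C2 diol by oxirane closure, and from a C15 silyl ether by desilylation and allylic oxidation.
- The cis α-methylene lactone comes from oxylactonisation of a C9 cyclohexanone by the C12 acid. The cyclohexane is closed at C7–C8 by an intramolecular Michael addition–elimination of a methyl-ketone enolate onto a 2-(acetoxymethyl)acrylate, which also unveils the exocyclic methylene.
- The Michael precursor comes from Nozaki–Hiyama–Kishi union of a C6 aldehyde with iodoacrylate fragment C, then oxidation, Felkin reduction and angeloylation.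
- C5 and quaternary C10 come from a dianionic Ireland–Claisen rearrangement of the ester of acid fragment A (from L-malate, carries C1) with allylic alcohol fragment B (from butynediol).
- Ring order: carbocycle, then γ-lactone, then oxirane.

Assumption: elemane numbering is used (C1/C2 oxirane, C10 quaternary, C5 acrolein-bearing, C6 angelate, C7/C8 lactone fusion, C9 carbinol, C11/C12/C13 lactone α-carbon/carbonyl/methylene, C15 aldehyde carbon); α is the face of the lactone oxygen; TBS = tert-butyldimethylsilyl, TES = triethylsilyl, TBDPS = tert-butyldiphenylsilyl. The route is a paper design; stereochemical outcomes are predictions from the stated models.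

**Fragment A**

Step 1
Reactants: 1 dimethyl (S)-malate
Product: 2 dimethyl (2S,3R)-2-hydroxy-3-methylbutanedioate
Conditions: LiN(iPr)2 (2.2 equiv), THF, −78 → −20 °C; MeI, −78 → 0 °C
Reagents that add atoms: iodomethane, CI
Why: Fráter–Seebach alkylation of the chelated alkoxide–enolate dianion puts methyl anti to the carbinol substituent; only the carbinol centre (future C1) matters later because this new centre is re-enolised in step 16.

Step 2
Reactants: 2 dimethyl (2S,3R)-2-hydroxy-3-methylbutanedioate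
Product: 3 methyl (2R,3S)-3,4-dihydroxy-2-methylbutanoate
Conditions: BH3·SMe2 (1.05 equiv), NaBH4 (5 mol %), THF, 20 °C; MeOH quench
Reagents that add atoms: none
Why: Hydroxyl-directed borane reduction goes through a five-membered alkoxyborane and reduces only the ester next to the free hydroxyl, leaving both stereocentres untouched.

Step 3
Reactants: 3 methyl (2R,3S)-3,4-dihydroxy-2-methylbutanoate
Product: 4 methyl (2R,3S)-4-(TBS-oxy)-3-hydroxy-2-methylbutanoate
Conditions: t-BuMe2SiCl (1.05 equiv), imidazole, CH2Cl2, 0 °C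
Reagents that add atoms: tert-butyldimethylsilyl chloride, CC(C)(C)[Si](C)(C)Cl
Why: Sterically controlled silylation takes the primary hydroxyl and leaves the hindered secondary one free.

Step 4
Reactants: 4 methyl (2R,3S)-4-(TBS-oxy)-3-hydroxy-2-methylbutanoate
Product: 5 (2R,3S)-4-(TBS-oxy)-3-hydroxy-2-methylbutanoic acid (fragment A)
Conditions: LiOH, THF–H2O, 0 °C; cold dilute HCl to pH 3
Reagents that add atoms: lithium hydroxide, [Li+].[OH-]
Why: Saponification of a methyl ester at 0 °C leaves the primary silyl ether and the carbinol centre intact.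

**Fragment B**

Step 5
Reactants: 6 but-2-yne-1,4-diol
Product: 7 4-(TBDPS-oxy)but-2-yn-1-ol
Conditions: NaH (1.0 equiv), t-BuPh2SiCl (1.0 equiv), THF, 0 °C
Reagents that add atoms: tert-butyldiphenylsilyl chloride, CC(C)(C)[Si](Cl)(c1ccccc1)c1ccccc1
Why: Monosilylation of a symmetric diol through its sparingly soluble monosodium alkoxide gives the mono-ether.

Step 6
Reactants: 7 4-(TBDPS-oxy)but-2-yn-1-ol
Product: 9 (Z)-4-(TBDPS-oxy)-3-iodobut-2-en-1-ol, via cyclic alkenylaluminate 8 (not isolated)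
Conditions: NaAlH2(OCH2CH2OMe)2, THF, 0 → 20 °C; then I2, −78 °C
Reagents that add atoms: iodine, II
Why: Hydroxyl-directed trans-hydroalumination puts aluminium on the distal alkyne carbon, and iodinolysis with retention gives the Z-iodide with iodine cis to CH2OH.

Step 7
Reactants: 9 (Z)-4-(TBDPS-oxy)-3-iodobut-2-en-1-ol
Product: 10 (Z)-1-(TBDPS-oxy)-2-iodo-4-(TES-oxy)but-2-ene
Conditions: Et3SiCl, imidazole, CH2Cl2, 0 °C
Reagents that add atoms: chlorotriethylsilane, CC[Si](Cl)(CC)CC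
Why: Routine silylation installs the one silyl ether that step 18 will later oxidise directly.

Step 8
Reactants: 10 (Z)-1-(TBDPS-oxy)-2-iodo-4-(TES-oxy)but-2-ene
Product: 11 (E)-2-[(TBDPS-oxy)methyl]-4-(TES-oxy)but-2-en-1-ol (fragment B)
Conditions: Pd(PPh3)4 (5 mol %), Bu3SnCH2OH (1.5 equiv), toluene, 90 °C
Reagents that add atoms: (tributylstannyl)methanol, CCCC[Sn](CCCC)(CCCC)CO
Why: Migita–Kosugi–Stille hydroxymethylation proceeds with retention, so the new CH2OH is cis to the CH2OSiEt3 arm, the geometry the rearrangement in step 16 needs.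

**Fragment C**

Step 9
Reactants: 12 methyl 2-(hydroxymethyl)prop-2-enoate
Product: 13 methyl 2-(bromomethyl)prop-2-enoate
Conditions: PBr3 (0.4 equiv), Et2O, −10 → 20 °C
Reagents that add atoms: phosphorus tribromide, BrP(Br)Br
Why: Bromide displaces the activated allylic phosphite ester (SN2 or SN2′ give the same product).

Step 10
Reactants: 13 methyl 2-(bromomethyl)prop-2-enoate
Product: 14 methyl 2,3-dibromo-2-(bromomethyl)propanoate
Conditions: Br2, CH2Cl2, 0 → 20 °C
Reagents that add atoms: bromine, BrBr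
Why: Electrophilic addition of bromine across the acrylate double bond gives a tribromide with two equivalent CH2Br arms.

Step 11
Reactants: 14 methyl 2,3-dibromo-2-(bromomethyl)propanoate
Product: 15 methyl (Z)-3-bromo-2-(bromomethyl)prop-2-enoate
Conditions: i-Pr2NEt (1.05 equiv), CH2Cl2, 0 °C
Reagents that add atoms: none
Why: E2 dehydrobromination can only use a CH2Br hydrogen and the α-bromide, and gives the isomer with vinylic bromine trans to the ester, as with methacrylate dibromides.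

Step 12
Reactants: 15 methyl (Z)-3-bromo-2-(bromomethyl)prop-2-enoate
Product: 16 methyl (E)-2-(acetoxymethyl)-3-bromoprop-2-enoate
Conditions: KOAc, DMF, 20 °C
Reagents that add atoms: potassium acetate, [K+].CC(=O)[O-]
Why: SN2 displacement of the allylic bromide is far faster than vinylic substitution, so only the CH2Br reacts.

Step 13
Reactants: 16 methyl (E)-2-(acetoxymethyl)-3-bromoprop-2-enoate
Product: 17 methyl (E)-2-(acetoxymethyl)-3-iodoprop-2-enoate (fragment C)
Conditions: NaI (2 equiv), CuI (5 mol %), MeNHCH2CH2NHMe (10 mol %), 1,4-dioxane, 100 °C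
Reagents that add atoms: sodium iodide, [Na+].[I-]
Why: Copper-catalysed vinylic Finkelstein exchange proceeds with retention and gives the iodide needed for mild nickel insertion in step 19.

**Acylating agent**

Step 14
Reactants: 18 angelic acid
Product: 19 (Z)-2-methylbut-2-enoic 2,4,6-trichlorobenzoic anhydride
Conditions: 2,4,6-Cl3C6H2COCl, Et3N, toluene, 20 °C
Reagents that add atoms: 2,4,6-trichlorobenzoyl chloride, O=C(Cl)c1c(Cl)cc(Cl)cc1Cl
Why: Yamaguchi mixed-anhydride formation activates the acid without nucleophilic catalysts, so the Z double bond does not isomerise.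

**Assembly**

Step 15
Reactants: 5 fragment A acid; 11 fragment B alcohol
Product: 20 (E)-2-[(TBDPS-oxy)methyl]-4-(TES-oxy)but-2-en-1-yl (2R,3S)-4-(TBS-oxy)-3-hydroxy-2-methylbutanoate
Conditions: EDCI·HCl, DMAP (10 mol %), CH2Cl2, 0 °C
Reagents that add atoms: none
Why: Steglich-type carbodiimide esterification acylates the primary allylic alcohol much faster than the hindered secondary hydroxyl of the acid.

Step 16
Reactants: 20 allyl β-hydroxy ester
Product: 23 (2R,3S)-2-[(1S)-2-(TBS-oxy)-1-(TES-oxy)ethyl]-4-[(TBDPS-oxy)methyl]-2-methyl-3-[(TES-oxy)methyl]pent-4-enoic acid, via hydroxy acid 21 (not isolated), via triethylsilyl ester 22 (not isolated)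
Conditions: LiN(iPr)2 (2.5 equiv), THF, −78 → 50 °C; then Et3SiCl, 0 °C; aq. NH4Cl
Reagents that add atoms: chlorotriethylsilane, CC[Si](Cl)(CC)CC
Why: In this dianionic Ireland–Claisen rearrangement the alkoxide–enolate lithium chelate fixes the enolate geometry (methyl cis to the allyloxy oxygen) and blocks the face carrying CH2OTBS, so the allyl unit adds through a chair from the open face with its cis CH2OSiEt3 arm axial, setting quaternary C10 and C5 relative to C1; the alkoxide is then capped in the same flask.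

Step 17
Reactants: 23 rearranged acid
Product: 24 (3R,4S)-3-[(1S)-2-(TBS-oxy)-1-(TES-oxy)ethyl]-5-[(TBDPS-oxy)methyl]-3-methyl-4-[(TES-oxy)methyl]hex-5-en-2-one
Conditions: MeLi (2.5 equiv), Et2O, 0 °C; inverse quench into aq. NH4Cl
Reagents that add atoms: methyllithium, [Li]C
Why: Methyllithium adds to the lithium carboxylate to give a stable gem-dialkoxide that collapses to the methyl ketone only on quench, and the α-quaternary centre prevents enolisation or over-addition.

Step 18
Reactants: 24 methyl ketone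
Product: 25 (2S,3R)-3-[(1S)-2-(TBS-oxy)-1-(TES-oxy)ethyl]-2-[3-(TBDPS-oxy)prop-1-en-2-yl]-3-methyl-4-oxopentanal
Conditions: (COCl)2, DMSO, CH2Cl2, −78 → −30 °C; Et3N
Reagents that add atoms: none
Why: Under Swern conditions a primary triethylsilyl ether is cleaved and oxidised directly to the aldehyde, while the secondary TES, primary TBS and TBDPS ethers are inert; the cold, brief base exposure protects the α-centre.

Step 19
Reactants: 25 aldehyde; 17 fragment C iodide
Product: 26 methyl (2E,5S,6R)-2-(acetoxymethyl)-4-hydroxy-6-methyl-7-oxo-5-[3-(TBDPS-oxy)prop-1-en-2-yl]-6-[(1S)-2-(TBS-oxy)-1-(TES-oxy)ethyl]oct-2-enoate (C4 epimers)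
Conditions: CrCl2 (4 equiv), NiCl2 (2 mol %), DMSO, 20 °C
Reagents that add atoms: none
Why: Nozaki–Hiyama–Kishi coupling adds the alkenylchromium reagent to the hindered aldehyde only, tolerating the ketone, esters and allylic acetate; the E geometry keeps the ester away from the new hydroxyl so no butenolide forms, and the carbinol configuration is irrelevant because it is oxidised next.

Step 20
Reactants: 26 allylic alcohol mixture
Product: 27 methyl (2E,5S,6R)-2-(acetoxymethyl)-6-methyl-4,7-dioxo-5-[3-(TBDPS-oxy)prop-1-en-2-yl]-6-[(1S)-2-(TBS-oxy)-1-(TES-oxy)ethyl]oct-2-enoate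
Conditions: Dess–Martin periodinane, NaHCO3, CH2Cl2, 0 °C
Reagents that add atoms: none
Why: Buffered Dess–Martin oxidation converges both epimers to one enone without epimerising the adjacent C5 centre.

Step 21
Reactants: 27 enone
Product: 28 methyl (2E,4R,5S,6R)-2-(acetoxymethyl)-4-hydroxy-6-methyl-7-oxo-5-[3-(TBDPS-oxy)prop-1-en-2-yl]-6-[(1S)-2-(TBS-oxy)-1-(TES-oxy)ethyl]oct-2-enoate
Conditions: NaBH4 (1.0 equiv), CeCl3·7H2O, MeOH, −78 °C
Reagents that add atoms: none
Why: Luche 1,2-reduction takes the activated enone carbonyl in preference to the neopentyl methyl ketone, and Felkin–Anh attack anti to the quaternary C10 group gives the C6 configuration of the target (the opposite of what carbon addition to the aldehyde gives).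

Step 22
Reactants: 28 allylic alcohol; 19 mixed anhydride
Product: 29 methyl (2E,4R,5S,6R)-2-(acetoxymethyl)-4-[(Z)-2-methylbut-2-enoyloxy]-6-methyl-7-oxo-5-[3-(TBDPS-oxy)prop-1-en-2-yl]-6-[(1S)-2-(TBS-oxy)-1-(TES-oxy)ethyl]oct-2-enoate
Conditions: NaHCO3, toluene, 80 °C
Reagents that add atoms: none
Why: Yamaguchi-type acylation goes at the less hindered angeloyl carbonyl, and the absence of nucleophilic amine catalysts avoids angelate-to-tiglate isomerisation.

Step 23
Reactants: 29 Michael precursor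
Product: 30 methyl 2-[(1R,2R,3S,4R)-2-[(Z)-2-methylbut-2-enoyloxy]-4-methyl-5-oxo-3-[3-(TBDPS-oxy)prop-1-en-2-yl]-4-[(1S)-2-(TBS-oxy)-1-(TES-oxy)ethyl]cyclohexyl]prop-2-enoate
Conditions: LiN(SiMe3)2 (1.1 equiv), THF, −78 → −20 °C
Reagents that add atoms: none
Why: The methyl ketone has only one enolisable site, and its enolate adds 6-exo to the acrylate β-carbon (intramolecular Michael addition), after which the ester enolate expels acetate to give the exocyclic methylene; a chair transition state with the C6 angelate and the new C7 arm equatorial sets C7 trans to the angelate.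

Step 24
Reactants: 30 keto ester
Product: 31 2-[(1R,2R,3S,4R)-2-[(Z)-2-methylbut-2-enoyloxy]-4-methyl-5-oxo-3-[3-(TBDPS-oxy)prop-1-en-2-yl]-4-[(1S)-2-(TBS-oxy)-1-(TES-oxy)ethyl]cyclohexyl]prop-2-enoic acid
Conditions: Me3SnOH (6 equiv), ClCH2CH2Cl, 80 °C; cold dilute HCl wash
Reagents that add atoms: trimethyltin hydroxide, C[Sn](C)(C)O
Why: Trimethyltin hydroxide cleaves unhindered methyl esters under near-neutral conditions and leaves the hindered secondary angelate and the silyl ethers alone.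

Step 25
Reactants: 31 keto acid
Product: 33 the 1,2-diol 9-ketone: compound 34 with the oxirane opened to C1–OH and C2–OH, via bis-silyl keto lactone 32 (not isolated)
Conditions: PhI(OH)OTs (1.3 equiv), MeCN, 20 °C; then H2O (10 vol %), 20 °C
Reagents that add atoms: none
Why: In this Moriarty–Koser oxylactonisation the ketone enol attacks trivalent iodine from the β face (anti to the axial C10 side chain) and the tethered carboxylate displaces iodobenzene with inversion, placing the C8 oxygen α and cis to C7; the liberated TsOH in wet acetonitrile then removes the TES and primary TBS ethers but not TBDPS.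

Step 26
Reactants: 33 diol keto lactone
Product: 34 the 9-ketone of 35 (oxirane closed, C15 still TBDPS ether)
Conditions: PPh3, i-PrO2CN=NCO2i-Pr, toluene, 0 → 20 °C
Reagents that add atoms: none
Why: Mitsunobu cyclodehydration activates the primary C2 hydroxyl and the C1 hydroxyl closes the oxirane with retention at C1; no other free hydroxyl is present because C9 is still a ketone.

Step 27
Reactants: 34 epoxy keto lactone
Product: 35 the 15-O-TBDPS allylic ether of 36 (CH2OTBDPS in place of the aldehyde of 37)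
Conditions: NaBH4, CeCl3·7H2O, MeOH–THF, −78 → −40 °C
Reagents that add atoms: none
Why: Hydride adds anti to the axial C8–O bond (polar Felkin–Anh) and away from the axial C10 oxiranyl group, that is from the β face, giving the equatorial 9α-alcohol; cerium suppresses conjugate reduction of the methylene lactone.

Step 28
Reactants: 35 silyl ether
Product: 36 the allylic alcohol of 37 (CH2OH in place of CHO)
Conditions: Bu4NF, AcOH (1:1), THF, 0 → 20 °C
Reagents that add atoms: none
Why: Acetic acid-buffered fluoride removes the primary allylic silyl ether without touching the oxirane, angelate or methylene lactone.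

Step 29
Reactants: 36 allylic alcohol
Product: 37 target, (1S,5R,6S,7R,8R,9S,10S)-6-angeloyloxy-1,2-epoxy-9-hydroxy-15-oxoelema-3,11(13)-dien-12,8-olide
Conditions: MnO2 (activated, 20 equiv), CH2Cl2, 20 °C
Reagents that add atoms: none
Why: Manganese dioxide oxidises only the allylic primary alcohol and leaves the secondary C9 carbinol untouched.

**Compound list**

1 | dimethyl (S)-malate | COC(=O)C[C@H](O)C(=O)OC | starting material
2 | dimethyl (2S,3R)-2-hydroxy-3-methylbutanedioate | COC(=O)[C@H](C)[C@H](O)C(=O)OC | intermediate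
3 | methyl (2R,3S)-3,4-dihydroxy-2-methylbutanoate | COC(=O)[C@H](C)[C@H](O)CO | intermediate
4 | methyl (2R,3S)-4-(TBS-oxy)-3-hydroxy-2-methylbutanoate | COC(=O)[C@H](C)[C@H](O)CO[Si](C)(C)C(C)(C)C | intermediate
5 | (2R,3S)-4-(TBS-oxy)-3-hydroxy-2-methylbutanoic acid (fragment A) | OC(=O)[C@H](C)[C@H](O)CO[Si](C)(C)C(C)(C)C | intermediate
6 | but-2-yne-1,4-diol | OCC#CCO | starting material
7 | 4-(TBDPS-oxy)but-2-yn-1-ol | OCC#CCO[Si](c1ccccc1)(c1ccccc1)C(C)(C)C | intermediate
8 | sodium 3-[(TBDPS-oxy)methyl]-2,2-bis(2-methoxyethoxy)-2,5-dihydro-1,2-oxaaluminol-2-uide (cyclic alkenylaluminate) | [Na+].COCCO[Al-]1(OCCOC)OCC=C1CO[Si](c1ccccc1)(c1ccccc1)C(C)(C)C | intermediate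
9 | (Z)-4-(TBDPS-oxy)-3-iodobut-2-en-1-ol | OC/C=C(\I)CO[Si](c1ccccc1)(c1ccccc1)C(C)(C)C | intermediate
10 | (Z)-1-(TBDPS-oxy)-2-iodo-4-(TES-oxy)but-2-ene | CC[Si](CC)(CC)OC/C=C(\I)CO[Si](c1ccccc1)(c1ccccc1)C(C)(C)C | intermediate
11 | (E)-2-[(TBDPS-oxy)methyl]-4-(TES-oxy)but-2-en-1-ol (fragment B; CH2OH cis to the CH2OTES arm) | CC[Si](CC)(CC)OC/C=C(\CO)CO[Si](c1ccccc1)(c1ccccc1)C(C)(C)C | intermediate
12 | methyl 2-(hydroxymethyl)prop-2-enoate | C=C(CO)C(=O)OC | starting material
13 | methyl 2-(bromomethyl)prop-2-enoate | C=C(CBr)C(=O)OC | intermediate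
14 | methyl 2,3-dibromo-2-(bromomethyl)propanoate | BrCC(Br)(CBr)C(=O)OC | intermediate
15 | methyl (Z)-3-bromo-2-(bromomethyl)prop-2-enoate | Br/C=C(\CBr)C(=O)OC | intermediate
16 | methyl (E)-2-(acetoxymethyl)-3-bromoprop-2-enoate | Br/C=C(\COC(C)=O)C(=O)OC | intermediate
17 | methyl (E)-2-(acetoxymethyl)-3-iodoprop-2-enoate (fragment C) | I/C=C(\COC(C)=O)C(=O)OC | intermediate
18 | angelic acid, (Z)-2-methylbut-2-enoic acid | C/C=C(/C)C(=O)O | starting material
19 | (Z)-2-methylbut-2-enoic 2,4,6-trichlorobenzoic anhydride | C/C=C(/C)C(=O)OC(=O)c1c(Cl)cc(Cl)cc1Cl | intermediate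
20 | (E)-2-[(TBDPS-oxy)methyl]-4-(TES-oxy)but-2-en-1-yl (2R,3S)-4-(TBS-oxy)-3-hydroxy-2-methylbutanoate | O=C(OC/C(CO[Si](c1ccccc1)(c1ccccc1)C(C)(C)C)=C\CO[Si](CC)(CC)CC)[C@H](C)[C@H](O)CO[Si](C)(C)C(C)(C)C | intermediate
21 | (2R,3S)-2-[(1S)-2-(TBS-oxy)-1-hydroxyethyl]-4-[(TBDPS-oxy)methyl]-2-methyl-3-[(TES-oxy)methyl]pent-4-enoic acid (formed as dilithium salt) | OC(=O)[C@@](C)([C@H](O)CO[Si](C)(C)C(C)(C)C)[C@@H](CO[Si](CC)(CC)CC)C(=C)CO[Si](c1ccccc1)(c1ccccc1)C(C)(C)C | intermediate
22 | triethylsilyl ester of 23 | CC[Si](CC)(CC)OC(=O)[C@@](C)([C@H](O[Si](CC)(CC)CC)CO[Si](C)(C)C(C)(C)C)[C@@H](CO[Si](CC)(CC)CC)C(=C)CO[Si](c1ccccc1)(c1ccccc1)C(C)(C)C | intermediate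
23 | (2R,3S)-2-[(1S)-2-(TBS-oxy)-1-(TES-oxy)ethyl]-4-[(TBDPS-oxy)methyl]-2-methyl-3-[(TES-oxy)methyl]pent-4-enoic acid | OC(=O)[C@@](C)([C@H](O[Si](CC)(CC)CC)CO[Si](C)(C)C(C)(C)C)[C@@H](CO[Si](CC)(CC)CC)C(=C)CO[Si](c1ccccc1)(c1ccccc1)C(C)(C)C | intermediate
24 | (3R,4S)-3-[(1S)-2-(TBS-oxy)-1-(TES-oxy)ethyl]-5-[(TBDPS-oxy)methyl]-3-methyl-4-[(TES-oxy)methyl]hex-5-en-2-one | CC(=O)[C@@](C)([C@H](O[Si](CC)(CC)CC)CO[Si](C)(C)C(C)(C)C)[C@@H](CO[Si](CC)(CC)CC)C(=C)CO[Si](c1ccccc1)(c1ccccc1)C(C)(C)C | intermediate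
25 | (2S,3R)-3-[(1S)-2-(TBS-oxy)-1-(TES-oxy)ethyl]-2-[3-(TBDPS-oxy)prop-1-en-2-yl]-3-methyl-4-oxopentanal | CC(=O)[C@@](C)([C@H](O[Si](CC)(CC)CC)CO[Si](C)(C)C(C)(C)C)[C@@H](C=O)C(=C)CO[Si](c1ccccc1)(c1ccccc1)C(C)(C)C | intermediate
26 | methyl (2E,5S,6R)-2-(acetoxymethyl)-4-hydroxy-6-methyl-7-oxo-5-[3-(TBDPS-oxy)prop-1-en-2-yl]-6-[(1S)-2-(TBS-oxy)-1-(TES-oxy)ethyl]oct-2-enoate, C4 epimers | CC(=O)[C@@](C)([C@H](O[Si](CC)(CC)CC)CO[Si](C)(C)C(C)(C)C)[C@@H](C(O)/C=C(\COC(C)=O)C(=O)OC)C(=C)CO[Si](c1ccccc1)(c1ccccc1)C(C)(C)C | intermediate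
27 | methyl (2E,5S,6R)-2-(acetoxymethyl)-6-methyl-4,7-dioxo-5-[3-(TBDPS-oxy)prop-1-en-2-yl]-6-[(1S)-2-(TBS-oxy)-1-(TES-oxy)ethyl]oct-2-enoate | CC(=O)[C@@](C)([C@H](O[Si](CC)(CC)CC)CO[Si](C)(C)C(C)(C)C)[C@@H](C(=O)/C=C(\COC(C)=O)C(=O)OC)C(=C)CO[Si](c1ccccc1)(c1ccccc1)C(C)(C)C | intermediate
28 | methyl (2E,4R,5S,6R)-2-(acetoxymethyl)-4-hydroxy-6-methyl-7-oxo-5-[3-(TBDPS-oxy)prop-1-en-2-yl]-6-[(1S)-2-(TBS-oxy)-1-(TES-oxy)ethyl]oct-2-enoate | CC(=O)[C@@](C)([C@H](O[Si](CC)(CC)CC)CO[Si](C)(C)C(C)(C)C)[C@@H]([C@H](O)/C=C(\COC(C)=O)C(=O)OC)C(=C)CO[Si](c1ccccc1)(c1ccccc1)C(C)(C)C | intermediate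
29 | 4-O-angeloyl ester of 28 | CC(=O)[C@@](C)([C@H](O[Si](CC)(CC)CC)CO[Si](C)(C)C(C)(C)C)[C@@H]([C@H](OC(=O)/C(C)=C\C)/C=C(\COC(C)=O)C(=O)OC)C(=C)CO[Si](c1ccccc1)(c1ccccc1)C(C)(C)C | intermediate
30 | methyl 2-[(1R,2R,3S,4R)-2-angeloyloxy-4-methyl-5-oxo-3-[3-(TBDPS-oxy)prop-1-en-2-yl]-4-[(1S)-2-(TBS-oxy)-1-(TES-oxy)ethyl]cyclohexyl]prop-2-enoate | O=C1C[C@H](C(=C)C(=O)OC)[C@@H](OC(=O)/C(C)=C\C)[C@@H](C(=C)CO[Si](c2ccccc2)(c2ccccc2)C(C)(C)C)[C@]1(C)[C@H](O[Si](CC)(CC)CC)CO[Si](C)(C)C(C)(C)C | intermediate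
31 | carboxylic acid of 30 | O=C1C[C@H](C(=C)C(=O)O)[C@@H](OC(=O)/C(C)=C\C)[C@@H](C(=C)CO[Si](c2ccccc2)(c2ccccc2)C(C)(C)C)[C@]1(C)[C@H](O[Si](CC)(CC)CC)CO[Si](C)(C)C(C)(C)C | intermediate
32 | 1-O-TES, 2-O-TBS ether of 33 (cis-fused α-methylene keto lactone) | C=C1C(=O)O[C@@H]2[C@H]1[C@@H](OC(=O)/C(C)=C\C)[C@@H](C(=C)CO[Si](c1ccccc1)(c1ccccc1)C(C)(C)C)[C@](C)([C@H](O[Si](CC)(CC)CC)CO[Si](C)(C)C(C)(C)C)C2=O | intermediate
33 | 1,2-diol 9-ketone (34 with the oxirane opened to C1–OH and C2–OH) | C=C1C(=O)O[C@@H]2[C@H]1[C@@H](OC(=O)/C(C)=C\C)[C@@H](C(=C)CO[Si](c1ccccc1)(c1ccccc1)C(C)(C)C)[C@](C)([C@H](O)CO)C2=O | intermediate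
34 | 9-ketone of 35 | C=C1C(=O)O[C@@H]2[C@H]1[C@@H](OC(=O)/C(C)=C\C)[C@@H](C(=C)CO[Si](c1ccccc1)(c1ccccc1)C(C)(C)C)[C@](C)([C@H]1CO1)C2=O | intermediate
35 | 15-O-TBDPS ether of 36 | C=C1C(=O)O[C@@H]2[C@H]1[C@@H](OC(=O)/C(C)=C\C)[C@@H](C(=C)CO[Si](c1ccccc1)(c1ccccc1)C(C)(C)C)[C@](C)([C@H]1CO1)[C@@H]2O | intermediate
36 | allylic alcohol of 37 (C15 CH2OH) | C=C1C(=O)O[C@@H]2[C@H]1[C@@H](OC(=O)/C(C)=C\C)[C@@H](C(=C)CO)[C@](C)([C@H]1CO1)[C@@H]2O | intermediate
37 | CNP0113462.5, (1S,5R,6S,7R,8R,9S,10S)-6-angeloyloxy-1,2-epoxy-9-hydroxy-15-oxoelema-3,11(13)-dien-12,8-olide | C=C1C(=O)O[C@@H]2[C@H]1[C@@H](OC(=O)/C(C)=C\C)[C@@H](C(=C)C=O)[C@](C)([C@H]1CO1)[C@@H]2O | target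

**Totals**

Total step count: 29. Longest linear sequence: 19 steps (steps 5–8 then 15–29; steps 1–4 then 15–29 is equally long).

**Steps most likely to fail, with fallbacks**

Step 16 (dianionic Ireland–Claisen). The lithium dianion may fragment or rearrange sluggishly at 50 °C. The fallback sets out from 20 and runs the shift through the silyl manifold. Deprotonation at −78 °C as before (the chelate still fixes the enolate geometry) is followed by trapping with Me3SiCl/Et3N to give the bis(trimethylsilyl) ketene acetal F1, which rearranges at 20 °C to the trimethylsilyl ester F2. Brief aqueous citric acid releases hydroxy acid 21, which is silylated in a separate flask (Et3SiOTf, 2,6-lutidine, CH2Cl2; then K2CO3/MeOH to cleave the silyl ester) to rejoin the route at 23.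

Step 25 (oxylactonisation). The iodane may attack the allyl silyl ether alkene, or the lactone may close trans. The fallback sets out from keto ester 30. LiN(SiMe3)2/Me3SiCl gives the trimethylsilyl enol ether F3. Rubottom oxidation (m-CPBA 1.0 equiv, NaHCO3, CH2Cl2, −20 °C; citric acid work-up) delivers oxygen from the same β face to give the 8β-hydroxy ketone F4. Me3SnOH frees the hydroxy acid F5, and Mitsunobu lactonisation (PPh3, diisopropyl azodicarboxylate) closes the ring with inversion at C8. This arrives at 32, which is desilylated to 33 with aqueous TsOH in MeCN as in step 25.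

Step 27 (C9 reduction). Borohydride may enter from the α face, since both faces of the ketone are hindered. The fallback sets out from 34 and changes the order. Bu4NF/AcOH first removes the silyl group to give the hydroxy ketone F6, whose axial C5 side arm now carries a free hydroxyl over the β face of C9 and no longer carries the bulky silyl group. Reduction with Me4NBH(OAc)3 (MeCN–AcOH, −30 °C) relies on internal hydride delivery from the borohydride bound to that hydroxyl, that is from the β face. This gives 36 directly and rejoins the route there.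

**Further compounds**

F1 | step 16 | bis(trimethylsilyl) ketene acetal of 20 (methyl cis to the allyloxy oxygen, C1–OSiMe3) | C/C(=C(/O[Si](C)(C)C)OC/C(CO[Si](c1ccccc1)(c1ccccc1)C(C)(C)C)=C\CO[Si](CC)(CC)CC)[C@H](O[Si](C)(C)C)CO[Si](C)(C)C(C)(C)C
F2 | step 16 | trimethylsilyl ester, 1-O-trimethylsilyl ether of 21 | C[Si](C)(C)OC(=O)[C@@](C)([C@H](O[Si](C)(C)C)CO[Si](C)(C)C(C)(C)C)[C@@H](CO[Si](CC)(CC)CC)C(=C)CO[Si](c1ccccc1)(c1ccccc1)C(C)(C)C
F3 | step 25 | trimethylsilyl enol ether of 30 (C8=C9) | C[Si](C)(C)OC1=C[C@H](C(=C)C(=O)OC)[C@@H](OC(=O)/C(C)=C\C)[C@@H](C(=C)CO[Si](c2ccccc2)(c2ccccc2)C(C)(C)C)[C@]1(C)[C@H](O[Si](CC)(CC)CC)CO[Si](C)(C)C(C)(C)C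
F4 | step 25 | 8β-hydroxy derivative of 30 | O=C1[C@@H](O)[C@H](C(=C)C(=O)OC)[C@@H](OC(=O)/C(C)=C\C)[C@@H](C(=C)CO[Si](c2ccccc2)(c2ccccc2)C(C)(C)C)[C@]1(C)[C@H](O[Si](CC)(CC)CC)CO[Si](C)(C)C(C)(C)C
F5 | step 25 | 8β-hydroxy derivative of 31 | O=C1[C@@H](O)[C@H](C(=C)C(=O)O)[C@@H](OC(=O)/C(C)=C\C)[C@@H](C(=C)CO[Si](c2ccccc2)(c2ccccc2)C(C)(C)C)[C@]1(C)[C@H](O[Si](CC)(CC)CC)CO[Si](C)(C)C(C)(C)C
F6 | step 27 | 15-hydroxy 9-ketone (34 without the silyl group) | C=C1C(=O)O[C@@H]2[C@H]1[C@@H](OC(=O)/C(C)=C\C)[C@@H](C(=C)CO)[C@](C)([C@H]1CO1)C2=O
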